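**Plan**

Locants: ring A = 7-oxabicyclo[4.1.0]hept-3-ene (C1 = oxirane carbon carrying the side chain, C2 and C5 = carbinols, C4 carries CH2OH, C6 = oxirane CH); ring B = cyclohexane C1'–C6' (C1' carries the diene); side chain C1''(OH)–C2''=C3''(Me)–C4''=C5''.
Retrosynthesis: the sp2–sp2 bond C3''–C4'' is cut last. Ring A then goes back through its two carbinol C–H bonds, the oxirane C–O bonds and a ketal to a p-methoxyphenol, and through C1''–C2'' to an aryl aldehyde plus propyne. Ring B goes back through C6'–O and the C1'–C2' ring bond to epoxygeranyl acetate.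
Forward: ring B closes first (Ti(III) 6-endo radical cyclisation), is hydrated and converted into an (E)-iodoalkene. Ring A travels as a benzene ring through hydroxymethylation and alkynylation, and is then dearomatised, epoxidised and reduced twice. The two halves are joined in the last step.
Enabling feature: C1'' is a secondary carbinol lying between the fully substituted oxirane carbon C1 and a methyl-capped alkyne. Ru-catalysed anti Si–H addition therefore puts silicon on C3'', cis to the carbinol. The partner is the unhindered terminal (E)-CH=CHI on C1' of ring B, and the fluoride that activates silicon also removes every silyl ether.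
Stereochemistry: C3' from Shi epoxidation, C1' from the chair cyclisation, C6' from equatorial O2 capture; C1'' from ligand-controlled alkynylation; the oxirane relayed from C1'' by directed epoxidation; C2 and C5 from hydride addition on the oxirane face; 2''Z from anti-hydrosilylation, 4''E from Takai olefination.

Key step: step 19

Assumption: the (S,S)-ProPhenol/Me2Zn catalyst is taken to add the propynyl group to the Si face of aldehyde 12; if the sense is the reverse, the (R,R)-ligand is used with no other change.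

**Route**

Step 1
Reactants: 1 geranyl acetate
Product: 2 (R)-6,7-epoxygeranyl acetate
Conditions: D-fructose-derived Shi ketone (0.3 equiv), Oxone, K2CO3, Bu4NHSO4, MeCN/DMM/aq. borate buffer (pH ca. 10.5), 0 °C
Reagents that add atoms: Oxone (potassium peroxymonosulfate), [K+].[O-]S(=O)(=O)OO
Why: Shi asymmetric epoxidation, in which the chiral dioxirane attacks only the electron-rich 6,7-olefin (the 2,3-olefin is deactivated by the allylic acetate) through the spiro transition state that should give the (R)-oxirane, whose retained C–O bond becomes the C3' carbinol.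

Step 2
Reactants: 2 (R)-6,7-epoxygeranyl acetate
Product: 3 [(1S,3R)-3-hydroxy-2,2-dimethyl-6-methylidenecyclohexyl]methyl acetate
Conditions: Cp2TiCl2 (2.2 equiv), Mn dust, THF, rt; aq. HCl work-up
Reagents that add atoms: none
Why: titanocene(III) epoxy-olefin radical cyclisation, in which homolysis of the tertiary C–O bond is followed by 6-endo-trig closure through a chair with the titanoxy and CH2OAc groups equatorial (C1' set 1,3-cis to C3'), and trapping by a second Ti(III) with β-hydride elimination gives the exocyclic olefin.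

Step 3
Reactants: 3 [(1S,3R)-3-hydroxy-2,2-dimethyl-6-methylidenecyclohexyl]methyl acetate
Product: 4 [(1S,3R,6R)-3,6-dihydroxy-2,2,6-trimethylcyclohexyl]methyl acetate
Conditions: Mn(dpm)3 (cat.), PhSiH3, O2 (1 atm), i-PrOH/CH2Cl2, 0 °C to rt; then PPh3
Reagents that add atoms: dioxygen, O=O
Why: Mukaiyama hydration (hydrogen-atom transfer to the 1,1-disubstituted olefin, then O2 capture), in which the tertiary radical should be trapped from the equatorial side, away from the axial methyl of the gem-dimethyl carbon 1,3 to it, giving the equatorial C6' hydroxyl trans to CH2OAc.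

Step 4
Reactants: 4 [(1S,3R,6R)-3,6-dihydroxy-2,2,6-trimethylcyclohexyl]methyl acetate
Product: 5 [(1S,3R,6R)-2,2,6-trimethyl-3,6-bis(triethylsilyloxy)cyclohexyl]methyl acetate
Conditions: TESOTf (3 equiv), 2,6-lutidine, CH2Cl2, -78 to 0 °C
Reagents that add atoms: triethylsilyl triflate, CC[Si](CC)(CC)OS(=O)(=O)C(F)(F)F
Why: silyl triflate silylation, reactive enough for the tertiary as well as the secondary alcohol, installing fluoride-labile groups that fall in the final step.

Step 5
Reactants: 5 [(1S,3R,6R)-2,2,6-trimethyl-3,6-bis(triethylsilyloxy)cyclohexyl]methyl acetate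
Product: 6 [(1S,3R,6R)-2,2,6-trimethyl-3,6-bis(triethylsilyloxy)cyclohexyl]methanol
Conditions: K2CO3, MeOH, rt
Reagents that add atoms: none
Why: base-catalysed transesterification of the primary acetate, to which the hindered secondary and tertiary TES ethers should be inert.

Step 6
Reactants: 6 [(1S,3R,6R)-2,2,6-trimethyl-3,6-bis(triethylsilyloxy)cyclohexyl]methanol
Product: 7 (1R,3R,6R)-2,2,6-trimethyl-3,6-bis(triethylsilyloxy)cyclohexane-1-carbaldehyde
Conditions: Dess–Martin periodinane, NaHCO3, CH2Cl2, 0 °C to rt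
Reagents that add atoms: none
Why: Dess–Martin oxidation under buffered, non-basic conditions, so that the α-stereocentre C1' is not epimerised and the β-silyloxy group is not eliminated.

Step 7
Reactants: 7 (1R,3R,6R)-2,2,6-trimethyl-3,6-bis(triethylsilyloxy)cyclohexane-1-carbaldehyde
Product: 8 (1R,3R,6R)-1-[(E)-2-iodoethenyl]-2,2,6-trimethyl-3,6-bis(triethylsilyloxy)cyclohexane
Conditions: CrCl2 (6 equiv), CHI3 (2 equiv), THF/dioxane, 0 °C to rt
Reagents that add atoms: iodoform, IC(I)I
Why: Takai olefination, in which the gem-dichromium species from iodoform adds to the aldehyde and anti-eliminates to the (E)-iodoalkene under non-basic conditions that leave C1' and the silyl ethers untouched.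

Step 8
Reactants: 9 4-bromo-2,5-dimethoxybenzaldehyde
Product: 10 4-bromo-2-hydroxy-5-methoxybenzaldehyde
Conditions: BCl3, CH2Cl2, -78 to 0 °C; aqueous work-up
Reagents that add atoms: none
Why: chelation-controlled Lewis acid demethylation, in which boron bound to the formyl oxygen cleaves only the ortho methyl ether and so frees the phenol that becomes the C2 oxygen.

Step 9
Reactants: 10 4-bromo-2-hydroxy-5-methoxybenzaldehyde
Product: 11 2-hydroxy-4-(hydroxymethyl)-5-methoxybenzaldehyde
Conditions: Bu3SnCH2OH, Pd(PPh3)4 (5 mol %), dioxane, 90 °C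
Reagents that add atoms: (tributylstannyl)methanol, OC[Sn](CCCC)(CCCC)CCCC
Why: Stille-type hydroxymethylation, with easy oxidative addition into the C–Br bond para to the formyl group and neutral conditions that tolerate the free phenol and aldehyde.

Step 10
Reactants: 11 2-hydroxy-4-(hydroxymethyl)-5-methoxybenzaldehyde
Product: 12 2-[tert-butyl(dimethyl)silyl]oxy-4-{[tert-butyl(dimethyl)silyl]oxymethyl}-5-methoxybenzaldehyde
Conditions: TBSCl (2.4 equiv), imidazole, DMF, rt
Reagents that add atoms: tert-butyldimethylsilyl chloride, CC(C)(C)[Si](C)(C)Cl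
Why: standard imidazole-promoted silylation of the phenol and the primary alcohol, removing both acidic protons before the organozinc step.

Step 11
Reactants: 12 2-[tert-butyl(dimethyl)silyl]oxy-4-{[tert-butyl(dimethyl)silyl]oxymethyl}-5-methoxybenzaldehyde
Product: 13 (1S)-1-[2-(TBSO)-4-(TBSOCH2)-5-methoxyphenyl]but-2-yn-1-ol
Conditions: propyne, Me2Zn, (S,S)-ProPhenol (20 mol %), Ph3P=O (40 mol %), toluene, 4 °C; aq. NH4Cl
Reagents that add atoms: propyne, CC#C
Why: zinc–ProPhenol catalysed asymmetric alkynylation of an aryl aldehyde, in which the dinuclear zinc alkynylide should deliver the propynyl group to the Si face and so set (S)-C1'' under ligand control.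

Step 12
Reactants: 13 (1S)-1-[2-(TBSO)-4-(TBSOCH2)-5-methoxyphenyl]but-2-yn-1-ol
Product: 14 5-{[tert-butyl(dimethyl)silyl]oxymethyl}-2-[(1S)-1-hydroxybut-2-yn-1-yl]-4-methoxyphenol
Conditions: KHF2, MeOH, rt
Reagents that add atoms: none
Why: bifluoride cleaves the phenolic silyl ether far faster than the alkyl one, and the absence of an alkoxide base should prevent silyl migration to the benzylic oxygen.

Step 13
Reactants: 14 5-{[tert-butyl(dimethyl)silyl]oxymethyl}-2-[(1S)-1-hydroxybut-2-yn-1-yl]-4-methoxyphenol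
Product: 15 5-{[tert-butyl(dimethyl)silyl]oxymethyl}-2-[(1S)-1-hydroxybut-2-yn-1-yl]-4,4-dimethoxycyclohexa-2,5-dien-1-one
Conditions: PhI(OAc)2, MeOH, 0 °C
Reagents that add atoms: methanol, CO
Why: hypervalent-iodine oxidative dearomatisation of a p-methoxyphenol, in which the aryloxy-λ3-iodane is attacked by methanol at the methoxy-bearing para carbon to give the p-quinone monoketal, leaving one carbonyl to steer the next step.

Step 14
Reactants: 15 5-{[tert-butyl(dimethyl)silyl]oxymethyl}-2-[(1S)-1-hydroxybut-2-yn-1-yl]-4,4-dimethoxycyclohexa-2,5-dien-1-one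
Product: 16 (1S,6R)-4-{[tert-butyl(dimethyl)silyl]oxymethyl}-1-[(1S)-1-hydroxybut-2-yn-1-yl]-5,5-dimethoxy-7-oxabicyclo[4.1.0]hept-3-en-2-one
Conditions: t-BuOOH (anhydrous), DBU, CH2Cl2, -20 to 0 °C
Reagents that add atoms: tert-butyl hydroperoxide, CC(C)(C)OO
Why: Weitz–Scheffer nucleophilic epoxidation, regioselective for the enone olefin whose β-carbon is unsubstituted (the other β-carbon carries CH2OTBS), with the peroxide anion hydrogen-bonded to the free C1'' hydroxyl and delivered on the face where that hydroxyl lies when the carbinol C–H eclipses the ring, which should give the oxirane threo to the carbinol (hydroxyl-directed nucleophilic epoxidation).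

Step 15
Reactants: 16 (1S,6R)-4-{[tert-butyl(dimethyl)silyl]oxymethyl}-1-[(1S)-1-hydroxybut-2-yn-1-yl]-5,5-dimethoxy-7-oxabicyclo[4.1.0]hept-3-en-2-one
Product: 17 (1R,6R)-4-{[tert-butyl(dimethyl)silyl]oxymethyl}-5,5-dimethoxy-1-[(1S)-1-(triethylsilyloxy)but-2-yn-1-yl]-7-oxabicyclo[4.1.0]hept-3-en-2-one
Conditions: TESCl, imidazole, DMAP (cat.), DMF, rt
Reagents that add atoms: triethylsilyl chloride, CC[Si](CC)(CC)Cl
Why: silylation of the only free hydroxyl, which enlarges the substituent on the face opposite the oxirane and removes an alkoxide that could otherwise deliver hydride from the wrong face in the next step.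

Step 16
Reactants: 17 (1R,6R)-4-{[tert-butyl(dimethyl)silyl]oxymethyl}-5,5-dimethoxy-1-[(1S)-1-(triethylsilyloxy)but-2-yn-1-yl]-7-oxabicyclo[4.1.0]hept-3-en-2-one
Product: 18 (1R,2S,6R)-4-{[tert-butyl(dimethyl)silyl]oxymethyl}-5,5-dimethoxy-1-[(1S)-1-(triethylsilyloxy)but-2-yn-1-yl]-7-oxabicyclo[4.1.0]hept-3-en-2-ol
Conditions: NaBH4, CeCl3·7H2O, MeOH, -78 °C
Reagents that add atoms: none
Why: Luche 1,2-reduction of the enone carbonyl, in which hydride should enter on the oxirane face because the opposite face is covered by the CH(OTES)(propynyl) group on the adjacent fully substituted oxirane carbon, giving the C2 hydroxyl trans to the oxirane oxygen.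

Step 17
Reactants: 18 (1R,2S,6R)-4-{[tert-butyl(dimethyl)silyl]oxymethyl}-5,5-dimethoxy-1-[(1S)-1-(triethylsilyloxy)but-2-yn-1-yl]-7-oxabicyclo[4.1.0]hept-3-en-2-ol
Product: 19 (1R,5S,6S)-3-{[tert-butyl(dimethyl)silyl]oxymethyl}-5-hydroxy-6-[(1S)-1-hydroxybut-2-yn-1-yl]-7-oxabicyclo[4.1.0]hept-3-en-2-one
Conditions: oxalic acid, THF/H2O, rt
Reagents that add atoms: water, O
Why: mild acid hydrolysis of the allylic dimethyl ketal to the enone (through the oxocarbenium ion) with concurrent loss of the acid-labile secondary TES ether, conditions under which the oxirane and the primary TBS ether should survive.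

Step 18
Reactants: 19 (1R,5S,6S)-3-{[tert-butyl(dimethyl)silyl]oxymethyl}-5-hydroxy-6-[(1S)-1-hydroxybut-2-yn-1-yl]-7-oxabicyclo[4.1.0]hept-3-en-2-one
Product: 20 (1S,2S,5R,6S)-4-{[tert-butyl(dimethyl)silyl]oxymethyl}-1-[(1S)-1-hydroxybut-2-yn-1-yl]-7-oxabicyclo[4.1.0]hept-3-ene-2,5-diol
Conditions: NaBH4, CeCl3·7H2O, MeOH, -78 °C
Reagents that add atoms: none
Why: Luche 1,2-reduction, in which hydride should again enter on the oxirane face (cerium bridging the carbonyl and oxirane oxygens, the opposite face screened by the pseudo-axial hydroxyl across the ring), giving the 2,5-cis-diol with both hydroxyls trans to the oxirane.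

Step 19
Reactants: 20 (1S,2S,5R,6S)-4-{[tert-butyl(dimethyl)silyl]oxymethyl}-1-[(1S)-1-hydroxybut-2-yn-1-yl]-7-oxabicyclo[4.1.0]hept-3-ene-2,5-diol; 8 (1R,3R,6R)-1-[(E)-2-iodoethenyl]-2,2,6-trimethyl-3,6-bis(triethylsilyloxy)cyclohexane
Product: 23 target, via alkenylsilane 21 (not isolated), via silylated diene 22 (not isolated)
Conditions: [Cp*Ru(MeCN)3]PF6 (5 mol %), BnMe2SiH (1.2 equiv), acetone, 0 °C to rt; volatiles removed; then 8, Pd2(dba)3·CHCl3 (5 mol %), TBAF (8 equiv), THF, rt to 40 °C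
Reagents that add atoms: none
Why: The cationic Ru(II) complex adds the Si–H bond across the only alkyne by the trans-hydrosilylation pathway (oxidative hydrometalation to an η2-vinyl ruthenium species, then silyl migration), so H and Si end up anti and silicon sits on the methyl-bearing carbon C3'', giving (Z)-alkenylsilane 21 with silicon cis to the carbinol. Fluoride then cleaves the benzyl–silicon bond to a silanolate held by the neighbouring C1'' oxygen as a five-membered siloxane, Pd(0) inserts into the C–I bond of 8, and transmetalation with reductive elimination (Hiyama–Denmark coupling) forms the C3''–C4'' bond with retention at both olefins to give 22. The closest known reaction type is Ru-catalysed trans-hydrosilylation of propargylic alcohols followed by fluoride-promoted Pd cross-coupling of the benzyldimethylsilyl alkenes with alkenyl iodides. No ring is closed and no stereocentre is formed; the 2''Z geometry comes from the anti addition and the 4''E geometry from the iodoalkene. The step needs regioselective silyl placement (secured by the propargylic oxygen and the hindered oxirane side opposite a small methyl terminus) and chemoselectivity for the alkyne over the trisubstituted ring olefin and the oxirane (the Ru catalyst leaves both alone and the oxirane is not allylic, so Pd(0) cannot ionise it). The same fluoride finally removes the TBS ether and the two TES ethers of 22 to release 23.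

**Compound list**

1 | geranyl acetate, (2E)-3,7-dimethylocta-2,6-dien-1-yl acetate | CC(=O)OC/C=C(\C)CCC=C(C)C | starting material
2 | (R)-6,7-epoxygeranyl acetate, (2E)-5-[(2R)-3,3-dimethyloxiran-2-yl]-3-methylpent-2-en-1-yl acetate | CC(=O)OC/C=C(\C)CC[C@H]1OC1(C)C | intermediate
3 | [(1S,3R)-3-hydroxy-2,2-dimethyl-6-methylidenecyclohexyl]methyl acetate (CH2OAc and OH cis) | CC(=O)OC[C@@H]1C(C)(C)[C@H](O)CCC1=C | intermediate
4 | [(1S,3R,6R)-3,6-dihydroxy-2,2,6-trimethylcyclohexyl]methyl acetate | CC(=O)OC[C@@H]1C(C)(C)[C@H](O)CC[C@@]1(C)O | intermediate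
5 | [(1S,3R,6R)-2,2,6-trimethyl-3,6-bis(triethylsilyloxy)cyclohexyl]methyl acetate | CC(=O)OC[C@@H]1C(C)(C)[C@H](O[Si](CC)(CC)CC)CC[C@@]1(C)O[Si](CC)(CC)CC | intermediate
6 | [(1S,3R,6R)-2,2,6-trimethyl-3,6-bis(triethylsilyloxy)cyclohexyl]methanol | OC[C@@H]1C(C)(C)[C@H](O[Si](CC)(CC)CC)CC[C@@]1(C)O[Si](CC)(CC)CC | intermediate
7 | (1R,3R,6R)-2,2,6-trimethyl-3,6-bis(triethylsilyloxy)cyclohexane-1-carbaldehyde | O=C[C@@H]1C(C)(C)[C@H](O[Si](CC)(CC)CC)CC[C@@]1(C)O[Si](CC)(CC)CC | intermediate
8 | (1R,3R,6R)-1-[(E)-2-iodoethenyl]-2,2,6-trimethyl-3,6-bis(triethylsilyloxy)cyclohexane | I/C=C/[C@@H]1C(C)(C)[C@H](O[Si](CC)(CC)CC)CC[C@@]1(C)O[Si](CC)(CC)CC | intermediate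
9 | 4-bromo-2,5-dimethoxybenzaldehyde | O=Cc1cc(OC)c(Br)cc1OC | starting material
10 | 4-bromo-2-hydroxy-5-methoxybenzaldehyde | O=Cc1cc(OC)c(Br)cc1O | intermediate
11 | 2-hydroxy-4-(hydroxymethyl)-5-methoxybenzaldehyde | O=Cc1cc(OC)c(CO)cc1O | intermediate
12 | 2-[tert-butyl(dimethyl)silyl]oxy-4-{[tert-butyl(dimethyl)silyl]oxymethyl}-5-methoxybenzaldehyde | O=Cc1cc(OC)c(CO[Si](C)(C)C(C)(C)C)cc1O[Si](C)(C)C(C)(C)C | intermediate
13 | (1S)-1-[2-(TBSO)-4-(TBSOCH2)-5-methoxyphenyl]but-2-yn-1-ol | CC#C[C@H](O)c1cc(OC)c(CO[Si](C)(C)C(C)(C)C)cc1O[Si](C)(C)C(C)(C)C | intermediate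
14 | 5-{[tert-butyl(dimethyl)silyl]oxymethyl}-2-[(1S)-1-hydroxybut-2-yn-1-yl]-4-methoxyphenol | CC#C[C@H](O)c1cc(OC)c(CO[Si](C)(C)C(C)(C)C)cc1O | intermediate
15 | 5-{[tert-butyl(dimethyl)silyl]oxymethyl}-2-[(1S)-1-hydroxybut-2-yn-1-yl]-4,4-dimethoxycyclohexa-2,5-dien-1-one | CC#C[C@H](O)C1=CC(OC)(OC)C(CO[Si](C)(C)C(C)(C)C)=CC1=O | intermediate
16 | (1S,6R)-4-{[tert-butyl(dimethyl)silyl]oxymethyl}-1-[(1S)-1-hydroxybut-2-yn-1-yl]-5,5-dimethoxy-7-oxabicyclo[4.1.0]hept-3-en-2-one (oxirane O threo to carbinol OH) | CC#C[C@H](O)[C@]12O[C@H]1C(OC)(OC)C(CO[Si](C)(C)C(C)(C)C)=CC2=O | intermediate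
17 | (1R,6R)-4-{[tert-butyl(dimethyl)silyl]oxymethyl}-5,5-dimethoxy-1-[(1S)-1-(triethylsilyloxy)but-2-yn-1-yl]-7-oxabicyclo[4.1.0]hept-3-en-2-one | CC#C[C@H](O[Si](CC)(CC)CC)[C@]12O[C@H]1C(OC)(OC)C(CO[Si](C)(C)C(C)(C)C)=CC2=O | intermediate
18 | (1R,2S,6R)-4-{[tert-butyl(dimethyl)silyl]oxymethyl}-5,5-dimethoxy-1-[(1S)-1-(triethylsilyloxy)but-2-yn-1-yl]-7-oxabicyclo[4.1.0]hept-3-en-2-ol (2-OH trans to oxirane O) | CC#C[C@H](O[Si](CC)(CC)CC)[C@]12O[C@H]1C(OC)(OC)C(CO[Si](C)(C)C(C)(C)C)=C[C@@H]2O | intermediate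
19 | (1R,5S,6S)-3-{[tert-butyl(dimethyl)silyl]oxymethyl}-5-hydroxy-6-[(1S)-1-hydroxybut-2-yn-1-yl]-7-oxabicyclo[4.1.0]hept-3-en-2-one | CC#C[C@H](O)[C@]12O[C@H]1C(=O)C(CO[Si](C)(C)C(C)(C)C)=C[C@@H]2O | intermediate
20 | (1S,2S,5R,6S)-4-{[tert-butyl(dimethyl)silyl]oxymethyl}-1-[(1S)-1-hydroxybut-2-yn-1-yl]-7-oxabicyclo[4.1.0]hept-3-ene-2,5-diol (both ring OH trans to oxirane O) | CC#C[C@H](O)[C@]12O[C@H]1[C@H](O)C(CO[Si](C)(C)C(C)(C)C)=C[C@@H]2O | intermediate
21 | (1S,2S,5R,6S)-1-{(1S,2Z)-3-[benzyl(dimethyl)silyl]-1-hydroxybut-2-en-1-yl}-4-{[tert-butyl(dimethyl)silyl]oxymethyl}-7-oxabicyclo[4.1.0]hept-3-ene-2,5-diol | C/C(=C/[C@H](O)[C@]12O[C@H]1[C@H](O)C(CO[Si](C)(C)C(C)(C)C)=C[C@@H]2O)[Si](C)(C)Cc1ccccc1 | intermediate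
22 | the target carrying a TBS ether on the C4 hydroxymethyl group and TES ethers on the C3' and C6' hydroxyls | CC(=C/[C@H](O)[C@]12O[C@H]1[C@H](O)C(CO[Si](C)(C)C(C)(C)C)=C[C@@H]2O)/C=C/[C@@H]1C(C)(C)[C@H](O[Si](CC)(CC)CC)CC[C@@]1(C)O[Si](CC)(CC)CC | intermediate
23 | (1R,2S,5R,6S)-1-{(1S,2Z,4E)-5-[(1R,3R,6R)-3,6-dihydroxy-2,2,6-trimethylcyclohexyl]-1-hydroxy-3-methylpenta-2,4-dien-1-yl}-4-(hydroxymethyl)-7-oxabicyclo[4.1.0]hept-3-ene-2,5-diol | CC(=C/[C@H](O)[C@]12O[C@H]1[C@H](O)C(CO)=C[C@@H]2O)/C=C/[C@@H]1C(C)(C)[C@H](O)CC[C@@]1(C)O | target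

**Count and risks**

Total step count: 19. Longest linear sequence: 12 steps (steps 8 to 19, from 9).

Steps most likely to fail:

1. Step 19. Transmetalation of the hindered, α-methyl alkenylsilicon species to palladium may be slower than fluoride-induced protodesilylation, and long exposure to basic fluoride may cause oxirane migration. The fallback sets out from 20 and 8 and comes back at 22. The Ru hydrosilylation would be run alone and alkenylsilane 21 isolated. Iododesilylation with NIS in hexafluoroisopropanol at 0 °C, with retention, would give (1S,2S,5R,6S)-4-{[tert-butyl(dimethyl)silyl]oxymethyl}-1-[(1S,2Z)-1-hydroxy-3-iodobut-2-en-1-yl]-7-oxabicyclo[4.1.0]hept-3-ene-2,5-diol F1. Iodoalkene 8 would be converted by iodine–lithium exchange (t-BuLi, Et2O, -78 °C) and Bu3SnCl into tributyl{(E)-2-[(1R,3R,6R)-2,2,6-trimethyl-3,6-bis(triethylsilyloxy)cyclohexyl]ethenyl}stannane F2. A neutral Stille coupling of the two (Pd(PPh3)4, copper(I) thiophene-2-carboxylate, tetrabutylammonium diphenylphosphinate, DMF, rt) should then give 22, which would be desilylated in a separate operation with acetic-acid-buffered TBAF to 23.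

2. Step 14. The facial selectivity may be poor or reversed: if peroxide addition is reversible, ring closure anti to the carbinol substituent could favour the erythro epoxy alcohol. The fallback sets out from 12 and comes back at 16, using that erythro preference on the mirror-image carbinol. Alkynylation of 12 with the (R,R)-ligand would give (1R)-1-[2-(TBSO)-4-(TBSOCH2)-5-methoxyphenyl]but-2-yn-1-ol F3. KHF2 would give the phenol 5-{[tert-butyl(dimethyl)silyl]oxymethyl}-2-[(1R)-1-hydroxybut-2-yn-1-yl]-4-methoxyphenol F4. PhI(OAc)2/MeOH would give the dienone 5-{[tert-butyl(dimethyl)silyl]oxymethyl}-2-[(1R)-1-hydroxybut-2-yn-1-yl]-4,4-dimethoxycyclohexa-2,5-dien-1-one F5. Epoxidation as in step 14 would give the erythro epoxy alcohol (1S,6R)-4-{[tert-butyl(dimethyl)silyl]oxymethyl}-1-[(1R)-1-hydroxybut-2-yn-1-yl]-5,5-dimethoxy-7-oxabicyclo[4.1.0]hept-3-en-2-one F6, which has the oxirane configuration of 16. Dess–Martin oxidation would give the epoxy ynone (1S,6R)-1-(but-2-ynoyl)-4-{[tert-butyl(dimethyl)silyl]oxymethyl}-5,5-dimethoxy-7-oxabicyclo[4.1.0]hept-3-en-2-one F7. Noyori transfer hydrogenation (RuCl(p-cymene)[(R,R)-TsDPEN], i-PrOH, rt), which reduces ynones in preference to the hindered ring enone and under catalyst control, should then give the (S)-carbinol 16.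

3. Step 18. Hydride may add on the face opposite the oxirane (attack antiperiplanar to the oxirane C–O bond), giving the C5 epimer.

**Further compounds**

F1 | step 19 | (1S,2S,5R,6S)-4-{[tert-butyl(dimethyl)silyl]oxymethyl}-1-[(1S,2Z)-1-hydroxy-3-iodobut-2-en-1-yl]-7-oxabicyclo[4.1.0]hept-3-ene-2,5-diol | C/C(I)=C/[C@H](O)[C@]12O[C@H]1[C@H](O)C(CO[Si](C)(C)C(C)(C)C)=C[C@@H]2O
F2 | step 19 | tributyl{(E)-2-[(1R,3R,6R)-2,2,6-trimethyl-3,6-bis(triethylsilyloxy)cyclohexyl]ethenyl}stannane | CCCC[Sn](CCCC)(CCCC)/C=C/[C@@H]1C(C)(C)[C@H](O[Si](CC)(CC)CC)CC[C@@]1(C)O[Si](CC)(CC)CC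
F3 | step 14 | (1R)-1-[2-(TBSO)-4-(TBSOCH2)-5-methoxyphenyl]but-2-yn-1-ol | CC#C[C@@H](O)c1cc(OC)c(CO[Si](C)(C)C(C)(C)C)cc1O[Si](C)(C)C(C)(C)C
F4 | step 14 | 5-{[tert-butyl(dimethyl)silyl]oxymethyl}-2-[(1R)-1-hydroxybut-2-yn-1-yl]-4-methoxyphenol | CC#C[C@@H](O)c1cc(OC)c(CO[Si](C)(C)C(C)(C)C)cc1O
F5 | step 14 | 5-{[tert-butyl(dimethyl)silyl]oxymethyl}-2-[(1R)-1-hydroxybut-2-yn-1-yl]-4,4-dimethoxycyclohexa-2,5-dien-1-one | CC#C[C@@H](O)C1=CC(OC)(OC)C(CO[Si](C)(C)C(C)(C)C)=CC1=O
F6 | step 14 | (1S,6R)-4-{[tert-butyl(dimethyl)silyl]oxymethyl}-1-[(1R)-1-hydroxybut-2-yn-1-yl]-5,5-dimethoxy-7-oxabicyclo[4.1.0]hept-3-en-2-one | CC#C[C@@H](O)[C@]12O[C@H]1C(OC)(OC)C(CO[Si](C)(C)C(C)(C)C)=CC2=O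
F7 | step 14 | (1S,6R)-1-(but-2-ynoyl)-4-{[tert-butyl(dimethyl)silyl]oxymethyl}-5,5-dimethoxy-7-oxabicyclo[4.1.0]hept-3-en-2-one | CC#CC(=O)[C@]12O[C@H]1C(OC)(OC)C(CO[Si](C)(C)C(C)(C)C)=CC2=O
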